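The dihydropyran (O1, C2–C6) is disconnected at C2–C3. C2 carries O1 and the methyl group, so it is the α-carbon of an O-vinyl lactic acid and can be generated as an α-oxy radical by photoredox decarboxylation. In one operation this radical closes the ring 6-exo onto a C4-bound alkenylboronate, sets C2 and C3 relative to the existing C4 centre and leaves a C–B bond as the masked C3 hydroxymethyl group. The precursor is an acyclic (S)-C4 (E)-alkenylboronate made from methyl coumalate, bearing the C5=C6 enol ether of lactic acid (either configuration) and the hydroxytyrosyl ester with its catechol protected as the dibenzyl ether.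

Key step: step 7

Remarks on the chemistry
- Ring numbering (O1, C2 methyl, C3 hydroxymethyl, C4 acetate arm, C5 methyl ester, C6) is also used for the acyclic intermediates.
- Structure check: (S) at C4 of the acyclic precursor and (2R,3S,4S) in the cyclised boronate describe the same spatial arrangement as the (2R,3R,4S) target. The C3 descriptor changes only because CH2B ranks below C4, whereas CH2OH ranks above it.
- Protecting group: the catechol is carried as benzyl ethers, because aryl silyl ethers are cleaved by carbonate bases in DMF and by fluoride released from trifluoroborates, and the route uses both.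
- Assumption: opening of methyl coumalate by an alkoxide ends at the thermodynamically preferred (2E,4E) push–pull dienoic acid.
- Assumption: the sense of induction known for Rh/BINAP with (E)-enoates carries over to this dienoate, so (R)-BINAP is specified; the antipodal ligand is used if the first correlation shows the opposite sense.

Step 1
Reactants: 1 hydroxytyrosol
Product: 2 2-[3,4-bis(benzyloxy)phenyl]ethan-1-ol
Conditions: BnBr (2.2 equiv), K2CO3 (3 equiv), acetone, reflux
Reagents that add atoms: benzyl bromide, BrCc1ccccc1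
Why: Williamson ether synthesis in which K2CO3 deprotonates only the two phenols (pKa about 10), so the phenoxides are benzylated and the aliphatic hydroxyl stays free.

Step 2
Reactants: 3 methyl coumalate; 4 tert-butyl lactate (racemic)
Product: 7 (2E,4E)-5-{[1-(tert-butoxy)-1-oxopropan-2-yl]oxy}-4-(methoxycarbonyl)penta-2,4-dienoic acid (racemic), via sodium alkoxide 5 (not isolated), via sodium dienoate 6 (not isolated)
Conditions: 4, NaH (1.05 equiv), THF, 0 °C; then 3, −20 °C → rt; 1 M HCl, 0 °C
Reagents that add atoms: none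
Why: Conjugate 1,6-addition of the lactate alkoxide to C6 of the 2-pyranone followed by ring opening (addition–elimination, the lactone oxygen leaving as carboxylate) gives the acyclic dienoate, which should settle in the (2E,4E) geometry because only the (2Z) form can re-close and the donor–acceptor conjugation eases rotation about the enoate double bond; the lactate centre is deliberately left racemic.

Step 3
Reactants: 7 (2E,4E)-5-{[1-(tert-butoxy)-1-oxopropan-2-yl]oxy}-4-(methoxycarbonyl)penta-2,4-dienoic acid; 2 2-[3,4-bis(benzyloxy)phenyl]ethan-1-ol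
Product: 8 2-[3,4-bis(benzyloxy)phenyl]ethyl (2E,4E)-5-{[1-(tert-butoxy)-1-oxopropan-2-yl]oxy}-4-(methoxycarbonyl)penta-2,4-dienoate
Conditions: DIC (1.2 equiv), DMAP (10 mol%), CH2Cl2, 0 °C → rt
Reagents that add atoms: none
Why: Steglich esterification (carbodiimide activation with DMAP acyl transfer) of the conjugated acid with a primary alcohol, in which no stereocentre is touched and the tert-butyl and methyl esters are inert.

Step 4
Reactants: 8 2-[3,4-bis(benzyloxy)phenyl]ethyl (2E,4E)-5-{[1-(tert-butoxy)-1-oxopropan-2-yl]oxy}-4-(methoxycarbonyl)penta-2,4-dienoate; 9 potassium vinyltrifluoroborate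
Product: 10 2-[3,4-bis(benzyloxy)phenyl]ethyl (3S)-3-[(E)-2-{[1-(tert-butoxy)-1-oxopropan-2-yl]oxy}-1-(methoxycarbonyl)ethenyl]pent-4-enoate (both lactate epimers)
Conditions: 9 (3 equiv), [Rh(cod)2]BF4 (5 mol%), (R)-BINAP (6 mol%), toluene/H2O (10:1), 100 °C
Reagents that add atoms: none
Why: Hayashi–Miyaura asymmetric conjugate addition in which the vinyl–rhodium species (monovalent rhodium) inserts the disubstituted enoate double bond in preference to the trisubstituted, donor-substituted C5=C6 acrylate, the ligand quadrant model places vinyl on the Re face of C4 to give the (S) centre, and water protonates the rhodium enolate.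

Step 5
Reactants: 10 2-[3,4-bis(benzyloxy)phenyl]ethyl (3S)-3-[(E)-2-{[1-(tert-butoxy)-1-oxopropan-2-yl]oxy}-1-(methoxycarbonyl)ethenyl]pent-4-enoate; 11 vinylboronic acid pinacol ester
Product: 12 2-[3,4-bis(benzyloxy)phenyl]ethyl (3S,4E)-3-[(E)-2-{[1-(tert-butoxy)-1-oxopropan-2-yl]oxy}-1-(methoxycarbonyl)ethenyl]-5-(4,4,5,5-tetramethyl-1,3,2-dioxaborolan-2-yl)pent-4-enoate
Conditions: 11 (5 equiv), second-generation Hoveyda–Grubbs catalyst RuCl2(H2IMes)(=CH-C6H4-2-OiPr) (5 mol%), CH2Cl2, 40 °C
Reagents that add atoms: none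
Why: Olefin cross-metathesis of the terminal vinyl group with excess vinylboronate (ethene is lost), a pairing that normally gives the (E)-alkenylboronate, while the trisubstituted electron-poor C5=C6 enol ether does not engage the ruthenium carbene and C4 is untouched.

Step 6
Reactants: 12 2-[3,4-bis(benzyloxy)phenyl]ethyl (3S,4E)-3-[(E)-2-{[1-(tert-butoxy)-1-oxopropan-2-yl]oxy}-1-(methoxycarbonyl)ethenyl]-5-(4,4,5,5-tetramethyl-1,3,2-dioxaborolan-2-yl)pent-4-enoate
Product: 13 2-{[(1E,3S,4E)-3-(2-{2-[3,4-bis(benzyloxy)phenyl]ethoxy}-2-oxoethyl)-2-(methoxycarbonyl)-5-(4,4,5,5-tetramethyl-1,3,2-dioxaborolan-2-yl)penta-1,4-dien-1-yl]oxy}propanoic acid (both epimers at the propanoate carbon)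
Conditions: TFA/CH2Cl2 (1:4), 0 °C → rt
Reagents that add atoms: none
Why: Acidolysis of the tert-butyl ester (alkyl–oxygen cleavage, isobutene lost) unmasks the lactic acid, while the aryl benzyl ethers, the vinylogous carbonate C5=C6–O1, the pinacol alkenylboronate and the other two esters tolerate brief exposure to dilute TFA.

Step 7
Reactants: 13 2-{[(1E,3S,4E)-3-(2-{2-[3,4-bis(benzyloxy)phenyl]ethoxy}-2-oxoethyl)-2-(methoxycarbonyl)-5-(4,4,5,5-tetramethyl-1,3,2-dioxaborolan-2-yl)penta-1,4-dien-1-yl]oxy}propanoic acid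
Product: 15 methyl (2R,3S,4S)-4-(2-{2-[3,4-bis(benzyloxy)phenyl]ethoxy}-2-oxoethyl)-2-methyl-3-[(4,4,5,5-tetramethyl-1,3,2-dioxaborolan-2-yl)methyl]-3,4-dihydro-2H-pyran-5-carboxylate, via caesium carboxylate 14 (not isolated)
Conditions: [Ir(dF(CF3)ppy)2(dtbbpy)]PF6 (2 mol%), Cs2CO3 (0.25 equiv), DMF (0.02 M), degassed, 450 nm LEDs, rt
Reagents that add atoms: none
Why: The photoexcited trivalent iridium complex oxidises carboxylate 14, CO2 is lost, and the planar α-oxy radical at C2 adds to the alkene carbon bound to C4; the resulting α-boryl radical is reduced by the divalent iridium species to a boron-stabilised carbanion, which is protonated by remaining acid 13 so that carboxylate and base are regenerated (radical–polar crossover). The closest known reaction type is the photoredox decarboxylative Giese-type addition of α-oxy and α-amino acid radicals to vinylboronic esters, used here in intramolecular form. The dihydropyran ring closes in the 6-exo-trig mode by forming C2–C3. C3 is controlled by the C4 stereocentre through a half-chair transition state in which the C4 hydrogen eclipses the alkene (least 1,3-allylic strain) and the acetate arm is pseudo-equatorial, so the borylmethyl group ends up trans to it; C2 is controlled by C3 because the methyl group of the planar radical takes the pseudo-equatorial position (2,3-trans), and both lactate epimers therefore converge on one product. The step needs 6-exo addition to beat 7-endo addition and 1,5-hydrogen transfer from the doubly allylic C4–H: the polarity match between the nucleophilic radical and the boron-substituted alkene, the α-boryl stabilisation of the exo adduct radical and the low hydrogen-abstracting power of a stabilised α-oxy radical should secure this, while high dilution suppresses intermolecular addition and the substoichiometric base leaves free acid to quench the carbanion before it can acylate the C4 ester.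

Step 8
Reactants: 15 methyl (2R,3S,4S)-4-(2-{2-[3,4-bis(benzyloxy)phenyl]ethoxy}-2-oxoethyl)-2-methyl-3-[(4,4,5,5-tetramethyl-1,3,2-dioxaborolan-2-yl)methyl]-3,4-dihydro-2H-pyran-5-carboxylate
Product: 16 methyl (2R,3R,4S)-4-(2-{2-[3,4-bis(benzyloxy)phenyl]ethoxy}-2-oxoethyl)-3-(hydroxymethyl)-2-methyl-3,4-dihydro-2H-pyran-5-carboxylate
Conditions: NaBO3·4H2O (4 equiv), THF/H2O (1:1), 0 °C → rt; pH 7 phosphate buffer work-up
Reagents that add atoms: sodium perborate tetrahydrate, [Na+].[O-]OB=O.O.O.O.O
Why: Perborate oxidation of the primary alkylboronate (1,2-shift of the C3 methylene from boron to oxygen with hydrolytic loss of boron) at about pH 9.5 is mild enough for both esters and the enol ether, involves no stereocentre, and short cold contact limits δ-lactonisation of the new alcohol onto the acetate ester.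

Step 9
Reactants: 16 methyl (2R,3R,4S)-4-(2-{2-[3,4-bis(benzyloxy)phenyl]ethoxy}-2-oxoethyl)-3-(hydroxymethyl)-2-methyl-3,4-dihydro-2H-pyran-5-carboxylate
Product: 17 methyl (2R,3R,4S)-4-{2-[2-(3,4-dihydroxyphenyl)ethoxy]-2-oxoethyl}-3-(hydroxymethyl)-2-methyl-3,4-dihydro-2H-pyran-5-carboxylate (CNP0204147.1)
Conditions: H2 (1 atm), 10% Pd/C, EtOAc, rt
Reagents that add atoms: none
Why: Hydrogenolysis of the two aryl benzyl ethers over palladium under neutral conditions, where the trisubstituted donor–acceptor C5=C6 bond is slow to hydrogenate and no acid or base is present to trigger lactonisation or ring opening.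

Compound list
1 | hydroxytyrosol | OCCc1ccc(O)c(O)c1 | starting material
2 | 2-[3,4-bis(benzyloxy)phenyl]ethan-1-ol | OCCc1ccc(OCc2ccccc2)c(OCc2ccccc2)c1 | intermediate
3 | methyl coumalate | COC(=O)C1=COC(=O)C=C1 | starting material
4 | tert-butyl lactate (racemic) | CC(O)C(=O)OC(C)(C)C | starting material
5 | sodium 1-(tert-butoxy)-1-oxopropan-2-olate | CC([O-])C(=O)OC(C)(C)C.[Na+] | intermediate (not isolated)
6 | sodium (2E,4E)-5-{[1-(tert-butoxy)-1-oxopropan-2-yl]oxy}-4-(methoxycarbonyl)penta-2,4-dienoate | COC(=O)/C(=C/OC(C)C(=O)OC(C)(C)C)/C=C/C(=O)[O-].[Na+] | intermediate (not isolated)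
7 | (2E,4E)-5-{[1-(tert-butoxy)-1-oxopropan-2-yl]oxy}-4-(methoxycarbonyl)penta-2,4-dienoic acid (racemic) | COC(=O)/C(=C/OC(C)C(=O)OC(C)(C)C)/C=C/C(=O)O | intermediate
8 | 2-[3,4-bis(benzyloxy)phenyl]ethyl (2E,4E)-5-{[1-(tert-butoxy)-1-oxopropan-2-yl]oxy}-4-(methoxycarbonyl)penta-2,4-dienoate | COC(=O)/C(=C/OC(C)C(=O)OC(C)(C)C)/C=C/C(=O)OCCc1ccc(OCc2ccccc2)c(OCc2ccccc2)c1 | intermediate
9 | potassium vinyltrifluoroborate | [K+].C=C[B-](F)(F)F | starting material
10 | 2-[3,4-bis(benzyloxy)phenyl]ethyl (3S)-3-[(E)-2-{[1-(tert-butoxy)-1-oxopropan-2-yl]oxy}-1-(methoxycarbonyl)ethenyl]pent-4-enoate (both lactate epimers) | COC(=O)/C(=C/OC(C)C(=O)OC(C)(C)C)[C@@H](CC(=O)OCCc1ccc(OCc2ccccc2)c(OCc2ccccc2)c1)C=C | intermediate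
11 | vinylboronic acid pinacol ester | C=CB1OC(C)(C)C(C)(C)O1 | starting material
12 | 2-[3,4-bis(benzyloxy)phenyl]ethyl (3S,4E)-3-[(E)-2-{[1-(tert-butoxy)-1-oxopropan-2-yl]oxy}-1-(methoxycarbonyl)ethenyl]-5-(4,4,5,5-tetramethyl-1,3,2-dioxaborolan-2-yl)pent-4-enoate | COC(=O)/C(=C/OC(C)C(=O)OC(C)(C)C)[C@@H](CC(=O)OCCc1ccc(OCc2ccccc2)c(OCc2ccccc2)c1)/C=C/B1OC(C)(C)C(C)(C)O1 | intermediate
13 | 2-{[(1E,3S,4E)-3-(2-{2-[3,4-bis(benzyloxy)phenyl]ethoxy}-2-oxoethyl)-2-(methoxycarbonyl)-5-(4,4,5,5-tetramethyl-1,3,2-dioxaborolan-2-yl)penta-1,4-dien-1-yl]oxy}propanoic acid (both epimers at the propanoate carbon; key-step precursor) | COC(=O)/C(=C/OC(C)C(=O)O)[C@@H](CC(=O)OCCc1ccc(OCc2ccccc2)c(OCc2ccccc2)c1)/C=C/B1OC(C)(C)C(C)(C)O1 | intermediate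
14 | caesium salt of acid 13 | COC(=O)/C(=C/OC(C)C(=O)[O-])[C@@H](CC(=O)OCCc1ccc(OCc2ccccc2)c(OCc2ccccc2)c1)/C=C/B1OC(C)(C)C(C)(C)O1.[Cs+] | intermediate (not isolated)
15 | methyl (2R,3S,4S)-4-(2-{2-[3,4-bis(benzyloxy)phenyl]ethoxy}-2-oxoethyl)-2-methyl-3-[(4,4,5,5-tetramethyl-1,3,2-dioxaborolan-2-yl)methyl]-3,4-dihydro-2H-pyran-5-carboxylate (key-step product) | COC(=O)C1=CO[C@H](C)[C@@H](CB2OC(C)(C)C(C)(C)O2)[C@@H]1CC(=O)OCCc1ccc(OCc2ccccc2)c(OCc2ccccc2)c1 | intermediate
16 | methyl (2R,3R,4S)-4-(2-{2-[3,4-bis(benzyloxy)phenyl]ethoxy}-2-oxoethyl)-3-(hydroxymethyl)-2-methyl-3,4-dihydro-2H-pyran-5-carboxylate | COC(=O)C1=CO[C@H](C)[C@@H](CO)[C@@H]1CC(=O)OCCc1ccc(OCc2ccccc2)c(OCc2ccccc2)c1 | intermediate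
17 | methyl (2R,3R,4S)-4-{2-[2-(3,4-dihydroxyphenyl)ethoxy]-2-oxoethyl}-3-(hydroxymethyl)-2-methyl-3,4-dihydro-2H-pyran-5-carboxylate | COC(=O)C1=CO[C@H](C)[C@@H](CO)[C@@H]1CC(=O)OCCc1ccc(O)c(O)c1 | target

Total step count: 9. Longest linear sequence: 8 steps (steps 2 to 9, from methyl coumalate).

Steps most likely to fail

Step 7. The ring closure is under kinetic control. Relief of 1,2-allylic strain between the C5 ester and the C4 arm may favour a half-chair with a pseudo-axial arm, which would erode facial selectivity at C3 and with it at C2. Hydrogen transfer from C4–H to the C2 radical may also compete with cyclisation. The fallback replaces kinetic by thermodynamic control. It sets out from 15 obtained as a mixture of C2/C3 stereoisomers. Oxidation under the conditions of step 8 should give the stereoisomeric 3-hydroxymethyl dihydropyrans F1. Dess–Martin periodinane with NaHCO3 in CH2Cl2 at 0 °C should convert these into the 3-formyl dihydropyrans F2. Catalytic Et3N in CH2Cl2 at rt should then equilibrate C2 and C3 by reversible retro-oxa-Michael ring opening and re-closure, the known ring–chain behaviour of 3-formyl-2-methyl-dihydropyran-5-carboxylates of the secoiridoid aglycone type. The equilibrium is expected to favour the all-trans (2R,3S,4S)-3-formyl dihydropyran F3, while C4 is not involved. Reduction with NaBH4 in MeOH/THF at −40 °C brings the material back to the route at 16.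

Step 4. The push–pull dienoate may insert too slowly into the vinyl–rhodium bond, so that hydrolytic loss of the vinyl reagent outruns addition, or the ligand may discriminate the faces of C4 poorly. The fallback moves stereocontrol from the catalyst to an auxiliary and sets out from acid 7. Coupling with (R)-4-benzyl-1,3-oxazolidin-2-one (DIC, DMAP, CH2Cl2) should give the N-dienoyl oxazolidinone F4. Addition of the vinyl cuprate from CH2=CHMgBr and CuBr·SMe2 (THF/Me2S, −78 → −30 °C) to the chelated s-cis imide, anti to the benzyl group and thus on the Re face of C4, should give the (3S)-vinyl imide F5. LiOH/H2O2 (THF/H2O, 0 °C) cleaves the auxiliary to the (3S)-pent-4-enoic acid F6, and esterification with 2 under the conditions of step 3 comes back to the route at 10.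

Step 5. Turnover at the branched allylic alkene may be slow, with catalyst decomposition and self-metathesis of 11 consuming the reagents before conversion is complete. The fallback exchanges metathesis for a boryl-Heck reaction and sets out from 10. Pd2(dba)3 (zerovalent palladium) with tBuP(3,5-tBu2C6H3)2, B-chlorocatecholborane, LiOTf and Cy2NMe in PhCF3 at 70 °C should borylate the terminal alkene by borylpalladation and β-hydride elimination, giving the (E)-alkenyl catechol boronate F7. Addition of pinacol to the same flask transesterifies boron and comes back to the route at 12.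

Further compounds
F1 | step 7 | methyl (4S)-4-(2-{2-[3,4-bis(benzyloxy)phenyl]ethoxy}-2-oxoethyl)-3-(hydroxymethyl)-2-methyl-3,4-dihydro-2H-pyran-5-carboxylate (mixture of C2/C3 stereoisomers) | COC(=O)C1=COC(C)C(CO)[C@@H]1CC(=O)OCCc1ccc(OCc2ccccc2)c(OCc2ccccc2)c1
F2 | step 7 | methyl (4S)-4-(2-{2-[3,4-bis(benzyloxy)phenyl]ethoxy}-2-oxoethyl)-3-formyl-2-methyl-3,4-dihydro-2H-pyran-5-carboxylate (mixture of C2/C3 stereoisomers) | COC(=O)C1=COC(C)C(C=O)[C@@H]1CC(=O)OCCc1ccc(OCc2ccccc2)c(OCc2ccccc2)c1
F3 | step 7 | methyl (2R,3S,4S)-4-(2-{2-[3,4-bis(benzyloxy)phenyl]ethoxy}-2-oxoethyl)-3-formyl-2-methyl-3,4-dihydro-2H-pyran-5-carboxylate | COC(=O)C1=CO[C@H](C)[C@@H](C=O)[C@@H]1CC(=O)OCCc1ccc(OCc2ccccc2)c(OCc2ccccc2)c1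
F4 | step 4 | (4R)-4-benzyl-3-[(2E,4E)-5-{[1-(tert-butoxy)-1-oxopropan-2-yl]oxy}-4-(methoxycarbonyl)penta-2,4-dienoyl]-1,3-oxazolidin-2-one | COC(=O)/C(=C/OC(C)C(=O)OC(C)(C)C)/C=C/C(=O)N1[C@H](Cc2ccccc2)COC1=O
F5 | step 4 | (4R)-4-benzyl-3-{(3S)-3-[(E)-2-{[1-(tert-butoxy)-1-oxopropan-2-yl]oxy}-1-(methoxycarbonyl)ethenyl]pent-4-enoyl}-1,3-oxazolidin-2-one | COC(=O)/C(=C/OC(C)C(=O)OC(C)(C)C)[C@@H](CC(=O)N1[C@H](Cc2ccccc2)COC1=O)C=C
F6 | step 4 | (3S)-3-[(E)-2-{[1-(tert-butoxy)-1-oxopropan-2-yl]oxy}-1-(methoxycarbonyl)ethenyl]pent-4-enoic acid | COC(=O)/C(=C/OC(C)C(=O)OC(C)(C)C)[C@@H](CC(=O)O)C=C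
F7 | step 5 | 2-[3,4-bis(benzyloxy)phenyl]ethyl (3S,4E)-5-(1,3,2-benzodioxaborol-2-yl)-3-[(E)-2-{[1-(tert-butoxy)-1-oxopropan-2-yl]oxy}-1-(methoxycarbonyl)ethenyl]pent-4-enoate | COC(=O)/C(=C/OC(C)C(=O)OC(C)(C)C)[C@@H](CC(=O)OCCc1ccc(OCc2ccccc2)c(OCc2ccccc2)c1)/C=C/B1Oc2ccccc2O1
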